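The 3,6-dihydro-1,2-dioxine ring (O1–O2–C3–C4=C5–C6) carries oxygen on both C3 and C6. This 1,4-relationship gives C4 and C5 the same (donor) polarity, so the C4–C5 bond is made by radical addition. In a single operation a manganese-generated C5 radical adds to methyl but-3-enoate, the C3 radical traps dioxygen, and the hydroperoxide closes on the C6 ketone. This delivers the whole 1,2-dioxane with all carbons in place. The precursor is an enantiopure β-keto sulfoxide, C16H33–CO–CH2–S(O)Tol. Its sulfinyl group enables the radical, makes the C3 epimers separable, and later leaves to unveil C4=C5.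

Key step: step 2

Remark (numbering, configuration): the ring locants O1, O2, C3–C6 are used for all compounds, open-chain ones included. The target is (3S,6R), so the methoxy group and the CH2CO2Me arm lie on opposite faces of the ring.

Remark (mobile centres): C5 and C6 of hemiketal 8 interconvert through ring–chain tautomerism. The epimer expected at equilibrium is drawn (equatorial sulfinyl, axial hydroxyl).

Remark (C6): replacing methoxy by methoxy is a degenerate exchange, so the share of 11 can only rise to its equilibrium value. Step 5 is therefore planned as equilibration, separation and recycling. A truly kinetic capture is kept as a fallback.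

Assumption: the 3S and 3R series of 8 are separable on silica or by crystallisation. The 3S series is identified by X-ray analysis, with the known sulfur configuration as internal reference.

Step 1
Reactants: 1 (R)-methyl p-tolyl sulfoxide; 2 methyl heptadecanoate
Product: 5 (R)-1-(p-tolylsulfinyl)octadecan-2-one, via lithiated sulfoxide 3 (not isolated), via lithium enolate 4 (not isolated)
Conditions: LiN(iPr)2 (2.1 equiv), THF, −78 °C; then 2, −78 → 0 °C; aq NH4Cl
Reagents that add atoms: none
Why: Claisen-type acylation of the α-sulfinyl carbanion 3 by the ester; the second equivalent of base stores the more acidic product as enolate 4, which prevents double addition, and the sulfur stereocentre is not touched, so 5 keeps the R configuration.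

Step 2
Reactants: 5 (R)-1-(p-tolylsulfinyl)octadecan-2-one; 6 methyl but-3-enoate
Product: 8 methyl 2-{(3S,5R,6S)-6-hexadecyl-6-hydroxy-5-[(R)-p-tolylsulfinyl]-1,2-dioxan-3-yl}acetate, via hydroperoxy ketone 7 (not isolated)
Conditions: Mn(OAc)3·2H2O (0.2 equiv), 6 (10 equiv), AcOH, stream of dry air (1 atm), 23 °C, dark; evaporate below 30 °C; SiO2 chromatography, then crystallisation to take the 3S series
Reagents that add atoms: dioxygen, O=O
Why: Mn(OAc)3 oxidises the enol of 5 to an electrophilic C5 radical that adds to the CH2 terminus of 6 (C4–C5); the secondary C3 radical resists oxidation by trivalent manganese and is taken by triplet dioxygen (C3–O2), and the peroxyl radical is reduced by Mn(OAc)2/AcOH to hydroperoxide 7 with return of Mn(OAc)3, so the metal is catalytic. The closest known reaction is the manganese triacetate aerobic three-component annulation of 1,3-dicarbonyl compounds and arylsulfinyl ketones with alkenes to 1,2-dioxan-3-ols, applied here to a less reactive monosubstituted alkene. The single ring, the 1,2-dioxane, closes by 6-exo-trig addition of the terminal hydroperoxide oxygen O1 to the C6 ketone. C3 forms without facial bias and is secured by separation, because the fixed R sulfur centre makes the 3S and 3R products diastereomers, while C5 and C6 remain mobile through 7 and its enol and should settle with equatorial sulfinyl and axial (anomeric) hydroxyl groups. The step needs terminal regioselectivity, which the steric and radical-stability bias of a monosubstituted alkene provides, and preference for alkene addition over direct oxygenation of the C5 radical, which the tenfold excess of 6 and the use of air instead of pure oxygen provide. The adduct radical sits gamma to sulfur, so loss of a sulfinyl radical by beta-scission is not open to it.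

Step 3
Reactants: 8 methyl 2-{(3S,5R,6S)-6-hexadecyl-6-hydroxy-5-[(R)-p-tolylsulfinyl]-1,2-dioxan-3-yl}acetate
Product: 9 methyl 2-{(3S,5R,6S)-6-hexadecyl-6-methoxy-5-[(R)-p-tolylsulfinyl]-1,2-dioxan-3-yl}acetate
Conditions: camphor-10-sulfonic acid (0.1 equiv), dry MeOH, 3 Å molecular sieves, 23 °C
Reagents that add atoms: methanol, CO
Why: Acid-catalysed ketalisation of a cyclic peroxyhemiketal (the counterpart of a Fischer glycosidation, known for 1,2-dioxan-3-ols): loss of water gives a peroxycarbenium ion at C6 that should take up methanol axially to give the anomerically favoured 6S ketal, which freezes the ring–chain equilibrium so that the later elimination can only give the ring alkene, and C3 is untouched.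

Step 4
Reactants: 9 methyl 2-{(3S,5R,6S)-6-hexadecyl-6-methoxy-5-[(R)-p-tolylsulfinyl]-1,2-dioxan-3-yl}acetate
Product: 10 methyl 2-[(3S,6S)-6-hexadecyl-6-methoxy-3,6-dihydro-1,2-dioxin-3-yl]acetate
Conditions: PhMe (0.01 M), powdered CaCO3 (insoluble acid buffer), argon, 100–110 °C, dark
Reagents that add atoms: none
Why: Thermal sulfoxide syn elimination (Ei): sulfur at C5 has beta hydrogens only at C4 (C6 is quaternary) and one of them is always cis to sulfur, so the C4=C5 alkene results and is held Z by the ring, while neutral conditions free of amine and phosphite spare the O–O bond, the ketal and the base-labile C3–O2 bond beta to the ester, and C3 and C6 are not involved.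

Step 5
Reactants: 10 methyl 2-[(3S,6S)-6-hexadecyl-6-methoxy-3,6-dihydro-1,2-dioxin-3-yl]acetate
Product: 11 methyl 2-[(3S,6R)-6-hexadecyl-6-methoxy-3,6-dihydro-1,2-dioxin-3-yl]acetate
Conditions: camphor-10-sulfonic acid (0.05 equiv), dry MeOH, 23 °C, until the epimer composition is constant; SiO2 chromatography; recovered 10 resubmitted
Reagents that add atoms: methanol, CO
Why: Acid-catalysed transketalisation (anomerisation): loss of methanol from 10 gives the flat, alkene-conjugated peroxycarbenium ion at C6, methanol returns from either face and C3 takes no part; since 11 can also keep its methoxy group pseudoaxial, at the small cost of a pseudoaxial C3 arm that faces only an oxygen lone pair, it should hold a useful share of the equilibrium mixture, from which it is separated while 10 is recycled.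

Compound list
1 | (R)-methyl p-tolyl sulfoxide | C[S@@](=O)c1ccc(C)cc1 | starting material
2 | methyl heptadecanoate | CCCCCCCCCCCCCCCCC(=O)OC | starting material
3 | [(R)-p-tolylsulfinyl]methyllithium (lithiated sulfoxide) | [Li]C[S@@](=O)c1ccc(C)cc1 | intermediate
4 | lithium (R)-1-(p-tolylsulfinyl)octadec-1-en-2-olate (lithium enolate of 5) | CCCCCCCCCCCCCCCCC([O-])=C[S@@](=O)c1ccc(C)cc1.[Li+] | intermediate
5 | (R)-1-(p-tolylsulfinyl)octadecan-2-one | CCCCCCCCCCCCCCCCC(=O)C[S@@](=O)c1ccc(C)cc1 | intermediate
6 | methyl but-3-enoate | C=CCC(=O)OC | starting material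
7 | methyl (3S)-3-hydroperoxy-6-oxo-5-[(R)-p-tolylsulfinyl]docosanoate (C5 mobile; 3S series shown) | CCCCCCCCCCCCCCCCC(=O)C([S@@](=O)c1ccc(C)cc1)C[C@H](CC(=O)OC)OO | intermediate
8 | methyl 2-{(3S,5R,6S)-6-hexadecyl-6-hydroxy-5-[(R)-p-tolylsulfinyl]-1,2-dioxan-3-yl}acetate | CCCCCCCCCCCCCCCC[C@@]1(O)[C@H]([S@@](=O)c2ccc(C)cc2)C[C@H](CC(=O)OC)OO1 | intermediate
9 | methyl 2-{(3S,5R,6S)-6-hexadecyl-6-methoxy-5-[(R)-p-tolylsulfinyl]-1,2-dioxan-3-yl}acetate | CCCCCCCCCCCCCCCC[C@@]1(OC)[C@H]([S@@](=O)c2ccc(C)cc2)C[C@H](CC(=O)OC)OO1 | intermediate
10 | methyl 2-[(3S,6S)-6-hexadecyl-6-methoxy-3,6-dihydro-1,2-dioxin-3-yl]acetate | CCCCCCCCCCCCCCCC[C@@]1(OC)C=C[C@H](CC(=O)OC)OO1 | intermediate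
11 | methyl 2-[(3S,6R)-6-hexadecyl-6-methoxy-3,6-dihydro-1,2-dioxin-3-yl]acetate | CCCCCCCCCCCCCCCC[C@]1(OC)C=C[C@H](CC(=O)OC)OO1 | target

Total step count: 5. Longest linear sequence: 5 (1 → 5 → 8 → 9 → 10 → 11).

Steps most likely to fail

**Step 2.**
- What may go wrong: addition of the C5 radical to a monosubstituted, unactivated alkene may be too slow. Direct oxygenation of that radical, hydrogen abstraction from the doubly activated CH2 of 6, or oxygen transfer to sulfur could then take over.
- The fallback forms C4–C5 by polar alkylation with a C4 electrophile and brings in the peroxide as H2O2. It sets out from 5 and returns at 9.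
- The sodium enolate of 5 (NaH, THF, 0 °C) is C-alkylated with methyl (E)-4-bromobut-2-enoate to methyl (2E)-6-oxo-5-[(R)-p-tolylsulfinyl]docos-2-enoate F1. This compound is kept cold because it can lose sulfenic acid.
- Urea–H2O2 with Sc(OTf)3 (cat.) in MeOH converts the ketone into methyl (2E)-6-hydroperoxy-6-methoxy-5-[(R)-p-tolylsulfinyl]docos-2-enoate F2.
- Et2NH (cat.) in CF3CH2OH closes the ring by 6-exo-trig oxa-Michael addition of the hydroperoxide to C3. The 3S isomer 9 is again isolated by chromatography, thanks to the sulfur stereocentre.

**Step 4.**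
- What may go wrong: at the temperature the ring sulfoxide needs, O–O homolysis or reduction of the peroxide by sulfenic-acid-derived sulfur species may compete with the syn elimination.
- The fallback eliminates before the ring is locked, where the sulfoxide is alpha to a ketone and leaves far more easily, and then repairs the alkene geometry with light. It sets out from 8 and returns at 11.
- Gentle warming of 8 (benzene, 50–60 °C) drains it through its open tautomer to methyl (3S,4E)-3-hydroperoxy-6-oxodocos-4-enoate F3.
- Irradiation through Pyrex (about 350 nm, benzene) isomerises the enone from E to Z. The Z isomer closes spontaneously to methyl 2-[(3S)-6-hexadecyl-6-hydroxy-3,6-dihydro-1,2-dioxin-3-yl]acetate F4.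
- Brief treatment with camphor-10-sulfonic acid in MeOH at 0 °C should give 11. Any 10 formed alongside enters step 5.

**Step 5.**
- What may go wrong: the equilibrium may lie so far towards the 6S epimer that recycling becomes tedious. Long exposure to acid may also erode the ring.
- The fallback replaces equilibration by kinetic capture from a different, more labile ketal. It sets out from 8 and returns at 11.
- Hemiketal 8 is ketalised in propan-2-ol (camphor-10-sulfonic acid, 3 Å sieves, 23 °C, where the methyl ester should not exchange) to methyl 2-{(3S,5R,6S)-6-hexadecyl-6-isopropoxy-5-[(R)-p-tolylsulfinyl]-1,2-dioxan-3-yl}acetate F5.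
- Thermolysis as in step 4 gives methyl 2-[(3S,6S)-6-hexadecyl-6-isopropoxy-3,6-dihydro-1,2-dioxin-3-yl]acetate F6.
- A branched alkoxy group ionises faster than methoxy. Short contact with pyridinium p-toluenesulfonate in MeOH at 0 °C should therefore consume F6 while the methyl ketals persist.
- Methanol should approach the flattened cation anti to the C3 arm, which leads to 11.

Further compounds
F1 | step 2 | methyl (2E)-6-oxo-5-[(R)-p-tolylsulfinyl]docos-2-enoate | CCCCCCCCCCCCCCCCC(=O)C(C/C=C/C(=O)OC)[S@@](=O)c1ccc(C)cc1
F2 | step 2 | methyl (2E)-6-hydroperoxy-6-methoxy-5-[(R)-p-tolylsulfinyl]docos-2-enoate | CCCCCCCCCCCCCCCCC(OC)(OO)C(C/C=C/C(=O)OC)[S@@](=O)c1ccc(C)cc1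
F3 | step 4 | methyl (3S,4E)-3-hydroperoxy-6-oxodocos-4-enoate | CCCCCCCCCCCCCCCCC(=O)/C=C/[C@H](CC(=O)OC)OO
F4 | step 4 | methyl 2-[(3S)-6-hexadecyl-6-hydroxy-3,6-dihydro-1,2-dioxin-3-yl]acetate (C6 mobile) | CCCCCCCCCCCCCCCCC1(O)C=C[C@H](CC(=O)OC)OO1
F5 | step 5 | methyl 2-{(3S,5R,6S)-6-hexadecyl-6-isopropoxy-5-[(R)-p-tolylsulfinyl]-1,2-dioxan-3-yl}acetate | CCCCCCCCCCCCCCCC[C@@]1(OC(C)C)[C@H]([S@@](=O)c2ccc(C)cc2)C[C@H](CC(=O)OC)OO1
F6 | step 5 | methyl 2-[(3S,6S)-6-hexadecyl-6-isopropoxy-3,6-dihydro-1,2-dioxin-3-yl]acetate | CCCCCCCCCCCCCCCC[C@@]1(OC(C)C)C=C[C@H](CC(=O)OC)OO1
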